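Remarks. Carotenoid locants are used for ring and chain positions of all intermediates (C1 = C(CH3)2, C3 = CH–O, C5 = C–CH3, C6 = ring carbon carrying the chain, C7–C11 along the chain; primed locants for the furanoid half). CIP descriptors are those of the compound actually named. Compounds 1, 6 and 19 are assumed to be catalogue chemicals (industrial intermediates of carotenoid and vitamin A manufacture). The target SMILES defines the all-E chain, and that isomer is planned.

## Analysis of the target

The target is (3S,5R,6R,3′S,5′R,8′R)-5′,8′-epoxy-5,6,5′,8′-tetrahydro-β,β-carotene-3,5,6,3′-tetrol, a C40 carotenoid of the latochrome type. An all-E octaene (C7=C8 to C9′=C10′, four chain methyl groups) joins two different end groups. One is a cyclohexane-3,5,6-triol whose tertiary C6 carbinol carries the chain. The other is a 2,5-dihydrofuran (ring O–C5′–C6′=C7′–C8′) fused to the cyclohexane at C5′–C6′. There are six stereocentres. On the left, 3-OH is trans to 5-OH and the vicinal tertiary 5,6-diol is trans. On the right, the ring oxygen at C5′ is trans to 3′-OH and H-8′ lies on the same face of the dihydrofuran as the C5′ methyl group. C3/C5 and C3′/C5′ have the same configuration, so both ends can be mapped onto one 5,6-epoxide that is anti to the C3 oxygen. The sensitive sites are the polyene (light, oxygen, acid, E/Z drift), the doubly allylic C8′–O bond (acid ionises it and scrambles C8′) and the tertiary allylic C6–OH (ionisable; a free 3-OH can bridge to C6). The hard part is C8′: a lone stereocentre outside the carbocycle, which the classical acid rearrangement of a 5,6-epoxide forms without control. The second difficulty is joining two different acid-labile ends to a symmetric chain.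

## Retrosynthetic reasoning

**Polyene.** Target 23 is cut at C11=C12 and C11′=C12′ into the triol dienal 18, the furanoid enal 15 and the symmetric C10 bis(phosphonium) salt 21, by way of the C25 salt 22. Cutting here keeps both end groups as aldehydes, so neither has to be turned into an allylic phosphonium salt under acid, which the C8′–O bond and the C6 carbinol would not survive. Salt 21 comes from dialdehyde 19 through diol 20. The forward reactions are two Wittig condensations under buffered conditions. The hindered 11Z/11′Z isomers relax thermally.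

**Key disconnection.** Enal 15 is traced through diol 14 to dibenzoate 13, and 13 is cut at the O–C8′ bond to give allenol 12. The dihydrofuran O–C5′–C6′=C7′–C8′ is a constitutional isomer of the α-hydroxyallene C5(OH)–C6=C7=C8, so no atom is added or lost. The allene axis is the only stereo element needed to define C8′. The forward reaction has to close the ring 5-endo with full axis-to-centre transfer.

**Allene.** Allenol 12 is traced to alkynyl epoxide 11 by cutting the C6–O bond in the SN2′ sense. The C6 centre of the epoxide becomes the axis, and the C5–O bond is kept and later becomes the furan oxygen. One epoxide thus supplies both C5′ and C8′.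

**Triol end.** Dienal 18 is traced through tetraol 17 and diol 16 to the same epoxide 11, now cut at C6–O with inversion by an oxygen nucleophile. The alkyne is kept through the hydrolysis because it cannot form the furanoid and gives a poorly stabilised cation. It is then turned into the 7E-alkene by hydroalumination directed by the new C6 hydroxyl.

**Epoxide.** Epoxide 11 needs its oxygen anti to the C3 oxygen, and no substrate-controlled epoxidation delivers that reliably. It is therefore traced to the syn epoxy alcohol 10 by inversion at C3, and 10 to the C3-epimeric dienynol 9 by hydroxyl-directed epoxidation.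

**Carbon skeleton.** Dienynol 9 is cut at C6–C7 into vinyl triflate 5 and enyne benzoate 7 (from 6). Triflate 5 fixes the C5=C6 position and comes from silyl ether 3 by reductive triflation through enolate 4. Ether 3 comes from alcohol 2, made by asymmetric transfer hydrogenation of 1.

## Alternatives that were turned down

**Alternative 1: late epoxide–furanoid rearrangement (the textbook route).**
- Disconnection: the O–C8′ bond is made by a 1,3-shift of the epoxide oxygen from C6′.
- Forward key step: dilute acid on the C40 epoxy-tetrol A1 (latoxanthin), assembled by double Wittig.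
- Why turned down: the ring expansion runs through the polyene-stabilised C6′ cation, and O5′ can add to either face of C8′. C8′ is therefore not controlled, and a C40 epimer pair must be separated at the last step. The same acid ionises the tertiary allylic C6–OH at the other end. Metal-catalysed versions of this vinyl-oxirane ring expansion are the same disconnection, and their stereochemical course on a polyene is not safe to predict.

**Alternative 2: singlet-oxygen [4+2] and oxygen extrusion.**
- Disconnection: both C–O bonds of a 1,2-dioxine are formed across C5 and C8, then one oxygen is removed.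
- Forward key step: cycloaddition of singlet oxygen to the s-cis C5=C6–C7=C8 diene of triene-diol A2 to give endoperoxide A3, followed by phosphine deoxygenation (ring contraction of the 1,2-dioxine to the 2,5-dihydrofuran).
- Why turned down: the diene is tetrasubstituted at C5=C6 and twisted out of s-cis. Ene reactions at C4–H and C18–H compete, and the face is governed only by the remote 3-OH. Phosphine deoxygenation collapses by SN2 with inversion at one carbon: at C8 this gives the wrong relative configuration, and at tertiary C5 it should not proceed. No steps are saved.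

**Alternative 3: etherification at a preformed C8 stereocentre.**
- Disconnection: the O–C8′ bond is made by substitution at C8.
- Forward key step: 5-exo-tet displacement (or palladium-allyl etherification) of the C8 carbonate in the (Z)-6(7)-ene A4, with C8 set by reagent-controlled ketone reduction.
- Why turned down: the Z geometry is needed at an exocyclic alkene flanked by two quaternary carbons, with no control element. The C8 leaving group is secondary and doubly allylic and will ionise to the same cation as in Alternative 1. The ketone, its reduction and the activation cost three to four extra steps.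

Key step: step 9

## Route

Step 1
Reactants: 1 2,6,6-trimethylcyclohex-2-ene-1,4-dione (ketoisophorone)
Product: 2 (R)-4-hydroxy-2,6,6-trimethylcyclohex-2-en-1-one
Conditions: RuCl[(R,R)-TsDPEN](p-cymene) (1 mol%), i-PrOH, rt
Reagents that add atoms: none
Why: Noyori-type asymmetric transfer hydrogenation; only the unhindered C4 carbonyl (between CH= and CH2) should react, because the C1 carbonyl sits between C(CH3)= and C(CH3)2. With the enone π-system in the aryl position of the quadrant model, the (R,R)-catalyst should give the (R)-carbinol, which later directs the epoxidation.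

Step 2
Reactants: 2 (R)-4-hydroxy-2,6,6-trimethylcyclohex-2-en-1-one
Product: 3 (R)-2,6,6-trimethyl-4-(triethylsilyloxy)cyclohex-2-en-1-one
Conditions: TESCl, imidazole, DMF, 0 °C → rt
Reagents that add atoms: chlorotriethylsilane CC[Si](Cl)(CC)CC
Why: Standard silylation of a secondary alcohol; the ether protects the hydroxyl through the enolate and coupling steps and is removed later by mild acid without touching a benzoate.

Step 3
Reactants: 3 (R)-2,6,6-trimethyl-4-(triethylsilyloxy)cyclohex-2-en-1-one
Product: 5 (S)-2,6,6-trimethyl-4-(triethylsilyloxy)cyclohex-1-en-1-yl trifluoromethanesulfonate, via lithium enolate 4 (not isolated)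
Conditions: L-Selectride, THF, −78 °C; then PhNTf2, −78 °C → rt
Reagents that add atoms: N-phenylbis(trifluoromethanesulfonimide) O=S(=O)(N(c1ccccc1)S(=O)(=O)C(F)(F)F)C(F)(F)F
Why: Reductive triflation; conjugate hydride addition to a β-unsubstituted enone with a hindered carbonyl gives the C1–C2 enolate regiospecifically, and O-sulfonylation fixes the later C5=C6 double bond. The silyloxy group is γ to the enolate carbon and cannot be eliminated.

Step 4
Reactants: 6 (E)-3-methylpent-2-en-4-yn-1-ol
Product: 7 (E)-3-methylpent-2-en-4-yn-1-yl benzoate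
Conditions: BzCl, pyridine, DMAP (cat.), CH2Cl2, 0 °C
Reagents that add atoms: benzoyl chloride O=C(Cl)c1ccccc1
Why: Acylation of the primary allylic alcohol; the ester masks C11–OH so that it cannot direct the vanadium epoxidation to C9=C10, and it tolerates all steps up to the deprotections.

Step 5
Reactants: 5 (S)-2,6,6-trimethyl-4-(triethylsilyloxy)cyclohex-1-en-1-yl trifluoromethanesulfonate; 7 (E)-3-methylpent-2-en-4-yn-1-yl benzoate
Product: 9 (E)-5-[(S)-4-hydroxy-2,6,6-trimethylcyclohex-1-en-1-yl]-3-methylpent-2-en-4-yn-1-yl benzoate, via triethylsilyl ether 8 (not isolated)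
Conditions: Pd(PPh3)4 (5 mol%), CuI (10 mol%), i-Pr2NH, THF, rt; then PPTS, MeOH, rt
Reagents that add atoms: none
Why: Sonogashira coupling of a cyclohexenyl triflate with a terminal enyne forms C6–C7 with the tetrasubstituted C5=C6 alkene already in place. Acid methanolysis then cleaves only the triethylsilyl ether and frees the directing hydroxyl.

Step 6
Reactants: 9 (E)-5-[(S)-4-hydroxy-2,6,6-trimethylcyclohex-1-en-1-yl]-3-methylpent-2-en-4-yn-1-yl benzoate
Product: 10 (E)-5-[(1R,4R,6R)-4-hydroxy-2,2,6-trimethyl-7-oxabicyclo[4.1.0]heptan-1-yl]-3-methylpent-2-en-4-yn-1-yl benzoate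
Conditions: VO(acac)2 (5 mol%), t-BuOOH (decane), CH2Cl2, 0 °C → rt
Reagents that add atoms: tert-butyl hydroperoxide CC(C)(C)OO
Why: Hydroxyl-directed vanadium epoxidation of a cyclic homoallylic alcohol delivers oxygen to the C5=C6 face syn to the C3 hydroxyl, which sets C5 and C6. The C9=C10 alkene and the alkyne carry no directing group and should not react.

Step 7
Reactants: 10 (E)-5-[(1R,4R,6R)-4-hydroxy-2,2,6-trimethyl-7-oxabicyclo[4.1.0]heptan-1-yl]-3-methylpent-2-en-4-yn-1-yl benzoate
Product: 11 (E)-5-[(1R,4S,6R)-4-(benzoyloxy)-2,2,6-trimethyl-7-oxabicyclo[4.1.0]heptan-1-yl]-3-methylpent-2-en-4-yn-1-yl benzoate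
Conditions: PPh3, DIAD, PhCO2H, THF, 0 °C → rt
Reagents that add atoms: benzoic acid OC(=O)c1ccccc1
Why: Mitsunobu inversion at the secondary C3 carbinol turns the syn relationship used for direction into the anti relationship (3-O trans to the epoxide) that both end groups need. It gives the final (3S) configuration and protects O3 in the same step.

Step 8
Reactants: 11 (E)-5-[(1R,4S,6R)-4-(benzoyloxy)-2,2,6-trimethyl-7-oxabicyclo[4.1.0]heptan-1-yl]-3-methylpent-2-en-4-yn-1-yl benzoate
Product: 12 (2E)-5-[(2R,4S)-4-(benzoyloxy)-2-hydroxy-2,6,6-trimethylcyclohexylidene]-3-methylpenta-2,4-dien-1-yl benzoate with (aS) allene axis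
Conditions: (IPr)CuCl (5 mol%), NaOt-Bu (5 mol%), polymethylhydrosiloxane, toluene, 0 °C; aq. NH4F work-up
Reagents that add atoms: none
Why: Copper hydride-catalysed SN2′ reduction of a propargyl oxirane; hydride enters at C8 anti to the departing C6–O bond, so the C6 centre becomes the (aS) axis with H-8 on the face opposite the 5-oxygen. C5 keeps its oxygen with retention.

Step 9
Reactants: 12 (2E)-5-[(2R,4S)-4-(benzoyloxy)-2-hydroxy-2,6,6-trimethylcyclohexylidene]-3-methylpenta-2,4-dien-1-yl benzoate with (aS) allene axis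
Product: 13 (2E)-3-[(2R,6S,7aR)-6-(benzoyloxy)-4,4,7a-trimethyl-2,4,5,6,7,7a-hexahydro-1-benzofuran-2-yl]but-2-en-1-yl benzoate
Conditions: Ph3PAuCl (2 mol%), AgBF4 (2 mol%), THF, 0 °C, dark; Et3N quench
Reagents that add atoms: none
Why: Cationic gold(I) binds the C7=C8 π-bond of the allene, the tertiary 5-hydroxyl adds to C8 anti to gold, and protodeauration of the C7–Au bond leaves the C6′=C7′ alkene. The closest known reaction is the gold-catalysed cycloisomerisation of α-hydroxyallenes to 2,5-dihydrofurans with axis-to-centre chirality transfer. The dihydrofuran closes in a 5-endo-trig mode on the allene, which puts O, C5, C6, C7 and C8 in the plane of the C6 substituents. C8′ is set by the allene axis alone: the O–C8 bond forms in that plane, so H-8 and C9 keep the faces they have in the allene, and with the (aS) axis H-8 ends cis to the C5 methyl group, which is (8′R). C5′ is carried over unchanged. The step needs selectivity for the allene over the C9=C10 alkene and over carbocyclisation of the vinylallene, and it needs the axis to survive. The hydroxyl held next to the allene, the low catalyst loading, the donor solvent and the low temperature are chosen to favour direct C–O bond formation over ionisation. The base quench protects the doubly allylic C8′–O bond of the product.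

Step 10
Reactants: 13 (2E)-3-[(2R,6S,7aR)-6-(benzoyloxy)-4,4,7a-trimethyl-2,4,5,6,7,7a-hexahydro-1-benzofuran-2-yl]but-2-en-1-yl benzoate
Product: 14 (2R,6S,7aR)-2-[(2E)-4-hydroxybut-2-en-2-yl]-4,4,7a-trimethyl-2,4,5,6,7,7a-hexahydro-1-benzofuran-6-ol
Conditions: NaOMe (0.2 equiv), MeOH, rt
Reagents that add atoms: none
Why: Zemplén transesterification removes both benzoates; the furanoid ether and C8′ are inert to methoxide.

Step 11
Reactants: 14 (2R,6S,7aR)-2-[(2E)-4-hydroxybut-2-en-2-yl]-4,4,7a-trimethyl-2,4,5,6,7,7a-hexahydro-1-benzofuran-6-ol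
Product: 15 (2E)-3-[(2R,6S,7aR)-6-hydroxy-4,4,7a-trimethyl-2,4,5,6,7,7a-hexahydro-1-benzofuran-2-yl]but-2-enal
Conditions: MnO2, CH2Cl2, rt
Reagents that add atoms: none
Why: Manganese dioxide oxidises only the primary allylic alcohol; the saturated secondary 3′-OH is untouched and the neutral medium leaves C8′ alone.

Step 12
Reactants: 11 (E)-5-[(1R,4S,6R)-4-(benzoyloxy)-2,2,6-trimethyl-7-oxabicyclo[4.1.0]heptan-1-yl]-3-methylpent-2-en-4-yn-1-yl benzoate
Product: 16 (2E)-5-[(1S,2R,4S)-4-(benzoyloxy)-1,2-dihydroxy-2,6,6-trimethylcyclohexyl]-3-methylpent-2-en-4-yn-1-yl benzoate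
Conditions: HClO4 (5 mol%), THF/H2O 3:1, 0 °C
Reagents that add atoms: water O
Why: Acid-catalysed epoxide hydrolysis in the borderline SN2 regime; water should attack propargylic C6 anti to the epoxide oxygen, which is the trans-diaxial (Fürst–Plattner) opening through the chair with equatorial benzoate and alkynyl groups. This inverts C6 and gives the trans 5,6-diol. The alkynyl group stabilises a cation too poorly for SN1 scrambling and cannot form a furanoid, and the benzoate on O3 prevents bridging from O3 to C6.

Step 13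
Reactants: 16 (2E)-5-[(1S,2R,4S)-4-(benzoyloxy)-1,2-dihydroxy-2,6,6-trimethylcyclohexyl]-3-methylpent-2-en-4-yn-1-yl benzoate
Product: 17 (1R,2R,4S)-1-[(1E,3E)-5-hydroxy-3-methylpenta-1,3-dien-1-yl]-2,6,6-trimethylcyclohexane-1,2,4-triol
Conditions: Red-Al (excess), THF, 0 °C → rt; aq. Rochelle salt
Reagents that add atoms: none
Why: Alkoxide-directed trans-hydroalumination of the tertiary propargylic alcohol gives the 7E-alkene after protonolysis. The same reagent reduces off both benzoates, so no separate deprotection is needed.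

Step 14
Reactants: 17 (1R,2R,4S)-1-[(1E,3E)-5-hydroxy-3-methylpenta-1,3-dien-1-yl]-2,6,6-trimethylcyclohexane-1,2,4-triol
Product: 18 (2E,4E)-3-methyl-5-[(1R,2R,4S)-1,2,4-trihydroxy-2,6,6-trimethylcyclohexyl]penta-2,4-dienal
Conditions: MnO2, acetone, rt
Reagents that add atoms: none
Why: Selective oxidation of the primary allylic alcohol; the tertiary allylic and the saturated secondary hydroxyls cannot be oxidised under these conditions.

Step 15
Reactants: 19 (2E,4E,6E)-2,7-dimethylocta-2,4,6-trienedial
Product: 20 (2E,4E,6E)-2,7-dimethylocta-2,4,6-triene-1,8-diol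
Conditions: NaBH4, MeOH/THF, 0 °C
Reagents that add atoms: none
Why: 1,2-Reduction of both conjugated aldehydes; the triene geometry is not affected.

Step 16
Reactants: 20 (2E,4E,6E)-2,7-dimethylocta-2,4,6-triene-1,8-diol
Product: 21 [(2E,4E,6E)-2,7-dimethylocta-2,4,6-triene-1,8-diyl]bis(triphenylphosphonium) dibromide
Conditions: PPh3·HBr (2.2 equiv), MeOH, rt
Reagents that add atoms: triphenylphosphine hydrobromide [Br-].[PH+](c1ccccc1)(c1ccccc1)c1ccccc1
Why: Standard conversion of polyene allylic alcohols into phosphonium salts through the allylic cation; attack at the primary termini gives the fully conjugated all-E bis-salt.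

Step 17
Reactants: 15 (2E)-3-[(2R,6S,7aR)-6-hydroxy-4,4,7a-trimethyl-2,4,5,6,7,7a-hexahydro-1-benzofuran-2-yl]but-2-enal; 21 [(2E,4E,6E)-2,7-dimethylocta-2,4,6-triene-1,8-diyl]bis(triphenylphosphonium) dibromide
Product: 22 {(2E,4E,6E,8E,10E)-11-[(2R,6S,7aR)-6-hydroxy-4,4,7a-trimethyl-2,4,5,6,7,7a-hexahydro-1-benzofuran-2-yl]-2,7-dimethyldodeca-2,4,6,8,10-pentaen-1-yl}triphenylphosphonium bromide
Conditions: 21 (3 equiv), 1,2-epoxybutane/EtOH, reflux, argon, dark
Reagents that add atoms: none
Why: Wittig condensation forming C11′=C12′; epoxybutane scavenges HBr and generates the ylide under near-neutral conditions, so the γ-hydrogen at C8′ of the enal is not removed. The excess of bis-salt favours mono-condensation, and any 11′Z isomer is carried on.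

Step 18
Reactants: 22 {(2E,4E,6E,8E,10E)-11-[(2R,6S,7aR)-6-hydroxy-4,4,7a-trimethyl-2,4,5,6,7,7a-hexahydro-1-benzofuran-2-yl]-2,7-dimethyldodeca-2,4,6,8,10-pentaen-1-yl}triphenylphosphonium bromide; 18 (2E,4E)-3-methyl-5-[(1R,2R,4S)-1,2,4-trihydroxy-2,6,6-trimethylcyclohexyl]penta-2,4-dienal
Product: 23 (3S,5R,6R,3′S,5′R,8′R)-5′,8′-epoxy-5,6,5′,8′-tetrahydro-β,β-carotene-3,5,6,3′-tetrol (target)
Conditions: 1,2-epoxybutane/EtOH, reflux, argon, dark; then heptane, 80 °C, crystallisation
Reagents that add atoms: none
Why: Second Wittig condensation forms C11=C12 and completes the octaene; the buffered medium tolerates the free hydroxyls and the acid-labile C8′–O and C6–OH groups. The sterically hindered 11Z and 11′Z isomers should relax thermally to the all-E compound.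

## Compound list

1 | 2,6,6-trimethylcyclohex-2-ene-1,4-dione (ketoisophorone) | CC1=CC(=O)CC(C)(C)C1=O | starting material
2 | (R)-4-hydroxy-2,6,6-trimethylcyclohex-2-en-1-one | CC1(C)C[C@@H](O)C=C(C)C1=O | intermediate
3 | (R)-2,6,6-trimethyl-4-(triethylsilyloxy)cyclohex-2-en-1-one | CC1(C)C[C@@H](O[Si](CC)(CC)CC)C=C(C)C1=O | intermediate
4 | lithium (S)-2,6,6-trimethyl-4-(triethylsilyloxy)cyclohex-1-en-1-olate | CC1(C)C[C@@H](O[Si](CC)(CC)CC)CC(C)=C1[O-].[Li+] | intermediate (not isolated)
5 | (S)-2,6,6-trimethyl-4-(triethylsilyloxy)cyclohex-1-en-1-yl trifluoromethanesulfonate | CC1(C)C[C@@H](O[Si](CC)(CC)CC)CC(C)=C1OS(=O)(=O)C(F)(F)F | intermediate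
6 | (E)-3-methylpent-2-en-4-yn-1-ol | C#C/C(C)=C/CO | starting material
7 | (E)-3-methylpent-2-en-4-yn-1-yl benzoate | C#C/C(C)=C/COC(=O)c1ccccc1 | intermediate
8 | (E)-3-methyl-5-[(S)-2,6,6-trimethyl-4-(triethylsilyloxy)cyclohex-1-en-1-yl]pent-2-en-4-yn-1-yl benzoate | CC1(C)C[C@@H](O[Si](CC)(CC)CC)CC(C)=C1C#C/C(C)=C/COC(=O)c1ccccc1 | intermediate (not isolated)
9 | (E)-5-[(S)-4-hydroxy-2,6,6-trimethylcyclohex-1-en-1-yl]-3-methylpent-2-en-4-yn-1-yl benzoate (C3 epimeric to the target, OH cis to the face that is epoxidised) | CC1(C)C[C@@H](O)CC(C)=C1C#C/C(C)=C/COC(=O)c1ccccc1 | intermediate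
10 | (E)-5-[(1R,4R,6R)-4-hydroxy-2,2,6-trimethyl-7-oxabicyclo[4.1.0]heptan-1-yl]-3-methylpent-2-en-4-yn-1-yl benzoate; carotenoid locants (3R,5R,6R), epoxide cis to 3-OH | C[C@@]12C[C@H](O)CC(C)(C)[C@]1(C#C/C(C)=C/COC(=O)c1ccccc1)O2 | intermediate
11 | (E)-5-[(1R,4S,6R)-4-(benzoyloxy)-2,2,6-trimethyl-7-oxabicyclo[4.1.0]heptan-1-yl]-3-methylpent-2-en-4-yn-1-yl benzoate; carotenoid locants (3S,5R,6R), epoxide trans to 3-OBz | C[C@@]12C[C@@H](OC(=O)c3ccccc3)CC(C)(C)[C@]1(C#C/C(C)=C/COC(=O)c1ccccc1)O2 | intermediate
12 | (2E)-5-[(2R,4S)-4-(benzoyloxy)-2-hydroxy-2,6,6-trimethylcyclohexylidene]-3-methylpenta-2,4-dien-1-yl benzoate, (aS) allene axis; carotenoid locants (3S,5R,6S); H-8 on the face opposite the 5-OH, C9 on the face of the 5-OH; the axis is written on the central allene carbon | C[C@@]1(O)C[C@@H](OC(=O)c2ccccc2)CC(C)(C)C1=[C@]=C([H])/C(C)=C/COC(=O)c1ccccc1 | intermediate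
13 | (2E)-3-[(2R,6S,7aR)-6-(benzoyloxy)-4,4,7a-trimethyl-2,4,5,6,7,7a-hexahydro-1-benzofuran-2-yl]but-2-en-1-yl benzoate | O=C(OC/C=C(\C)[C@H]1C=C2C(C)(C)C[C@H](OC(=O)c3ccccc3)C[C@@]2(C)O1)c1ccccc1 | intermediate
14 | (2R,6S,7aR)-2-[(2E)-4-hydroxybut-2-en-2-yl]-4,4,7a-trimethyl-2,4,5,6,7,7a-hexahydro-1-benzofuran-6-ol | OC/C=C(\C)[C@H]1C=C2C(C)(C)C[C@H](O)C[C@@]2(C)O1 | intermediate
15 | (2E)-3-[(2R,6S,7aR)-6-hydroxy-4,4,7a-trimethyl-2,4,5,6,7,7a-hexahydro-1-benzofuran-2-yl]but-2-enal | O=C/C=C(\C)[C@H]1C=C2C(C)(C)C[C@H](O)C[C@@]2(C)O1 | intermediate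
16 | (2E)-5-[(1S,2R,4S)-4-(benzoyloxy)-1,2-dihydroxy-2,6,6-trimethylcyclohexyl]-3-methylpent-2-en-4-yn-1-yl benzoate; carotenoid locants (3S,5R,6S), 5-OH and 6-OH trans | O=C(OC/C=C(C)/C#C[C@@]1(O)C(C)(C)C[C@H](OC(=O)c2ccccc2)C[C@@]1(C)O)c1ccccc1 | intermediate
17 | (1R,2R,4S)-1-[(1E,3E)-5-hydroxy-3-methylpenta-1,3-dien-1-yl]-2,6,6-trimethylcyclohexane-1,2,4-triol | OC/C=C(C)/C=C/[C@@]1(O)C(C)(C)C[C@H](O)C[C@@]1(C)O | intermediate
18 | (2E,4E)-3-methyl-5-[(1R,2R,4S)-1,2,4-trihydroxy-2,6,6-trimethylcyclohexyl]penta-2,4-dienal | O=C/C=C(C)/C=C/[C@@]1(O)C(C)(C)C[C@H](O)C[C@@]1(C)O | intermediate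
19 | (2E,4E,6E)-2,7-dimethylocta-2,4,6-trienedial | O=C/C(C)=C/C=C/C=C(C)/C=O | starting material
20 | (2E,4E,6E)-2,7-dimethylocta-2,4,6-triene-1,8-diol | OC/C(C)=C/C=C/C=C(C)/CO | intermediate
21 | [(2E,4E,6E)-2,7-dimethylocta-2,4,6-triene-1,8-diyl]bis(triphenylphosphonium) dibromide | [Br-].[Br-].c1ccccc1[P+](c1ccccc1)(c1ccccc1)C/C(C)=C/C=C/C=C(C)/C[P+](c1ccccc1)(c1ccccc1)c1ccccc1 | intermediate
22 | {(2E,4E,6E,8E,10E)-11-[(2R,6S,7aR)-6-hydroxy-4,4,7a-trimethyl-2,4,5,6,7,7a-hexahydro-1-benzofuran-2-yl]-2,7-dimethyldodeca-2,4,6,8,10-pentaen-1-yl}triphenylphosphonium bromide | [Br-].c1ccccc1[P+](c1ccccc1)(c1ccccc1)C/C(C)=C/C=C/C=C(C)/C=C/C=C(\C)[C@H]1C=C2C(C)(C)C[C@H](O)C[C@@]2(C)O1 | intermediate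
23 | (3S,5R,6R,3′S,5′R,8′R)-5′,8′-epoxy-5,6,5′,8′-tetrahydro-β,β-carotene-3,5,6,3′-tetrol | CC(/C=C/C=C(C)/C=C/[C@@]1(O)C(C)(C)C[C@H](O)C[C@@]1(C)O)=C\C=C\C=C(C)\C=C\C=C(/C)[C@H]1C=C2C(C)(C)C[C@H](O)C[C@@]2(C)O1 | target

## Step count and risks

Total step count: 18. Longest linear sequence: 12 (steps 1, 2, 3, 5, 6, 7, 8, 9, 10, 11, 17, 18). The left branch (steps 12–14) and the C10 unit (steps 15, 16) join convergently.

**Step 9 (key step).**
- What may go wrong: the gold–allene complex may ionise to a vinyl-stabilised allyl cation, which loses the axial information and gives both configurations at C8′. The vinylallene may carbocyclise. The product may re-ionise at its doubly allylic C8′–O bond.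
- Fallback: set out from 12 and close the ring by halo-etherification with N-iodosuccinimide (CH2Cl2, NaHCO3, −20 °C). Iodonium formation at C7=C8 and anti attack of O5 at C8 use the same in-plane geometry and should give the 7′-iodo derivative of 13, (2E)-3-[(2S,6S,7aR)-6-(benzoyloxy)-3-iodo-4,4,7a-trimethyl-2,4,5,6,7,7a-hexahydro-1-benzofuran-2-yl]but-2-en-1-yl benzoate F1. Radical deiodination (Bu3SnH, Et3B, toluene, rt) then returns to the route at 13.

**Step 8.**
- What may go wrong: hydride delivery may lose its anti sense, for example through syn elimination from a vinylcopper intermediate, which would erode the axis. The benzoates or the enyne may be reduced.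
- Fallback: set out from 11 and use palladium(0)-catalysed hydrogenolysis of the alkynyl oxirane with formic acid and triethylamine (Pd2(dba)3, PBu3, THF). Oxidative addition anti to the C6–O bond gives an allenylpalladium species, and the hydride is then transferred from the metal with retention, so the anti outcome rests on a different mechanism. This fallback makes no new isolated compound (F0) and returns at 12.

**Step 12.**
- What may go wrong: water may enter at the less hindered C5 terminus, or C6 may scramble by partial SN1 ionisation. Either gives the wrong relative configuration of the diol.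
- Fallback: set out from 9 and use the diastereomeric epoxide, for which attack at C5 is the desired, trans-diaxial and less hindered opening.
  - Mitsunobu inversion with chloroacetic acid gives (E)-5-[(R)-4-(chloroacetoxy)-2,6,6-trimethylcyclohex-1-en-1-yl]-3-methylpent-2-en-4-yn-1-yl benzoate F2.
  - Selective methanolysis of the chloroacetate (K2CO3, MeOH, 0 °C) gives (E)-5-[(R)-4-hydroxy-2,6,6-trimethylcyclohex-1-en-1-yl]-3-methylpent-2-en-4-yn-1-yl benzoate F3.
  - Directed epoxidation (VO(acac)2, t-BuOOH) gives (E)-5-[(1S,4S,6S)-4-hydroxy-2,2,6-trimethyl-7-oxabicyclo[4.1.0]heptan-1-yl]-3-methylpent-2-en-4-yn-1-yl benzoate F4, with the epoxide cis to a 3-OH that already has the final configuration and cannot bridge.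
  - Acid hydrolysis with inversion at C5 gives (2E)-3-methyl-5-[(1S,2R,4S)-1,2,4-trihydroxy-2,6,6-trimethylcyclohexyl]pent-2-en-4-yn-1-yl benzoate F5.
  - Red-Al reduction of F5 returns to the route at 17.

**Step 17.**
- What may go wrong: the first Wittig product is a more acidic phosphonium salt than 21, so a second condensation with another molecule of 15 can compete. The new double bond may form as an E/Z mixture.
- Fallback: set out from 20 and use phosphonate carbanions formed irreversibly with one equivalent of base.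
  - PBr3 gives (2E,4E,6E)-1,8-dibromo-2,7-dimethylocta-2,4,6-triene F6.
  - Arbuzov reaction with P(OEt)3 gives tetraethyl [(2E,4E,6E)-2,7-dimethylocta-2,4,6-triene-1,8-diyl]bis(phosphonate) F7.
  - Horner–Wadsworth–Emmons reaction of F7 in excess (NaHMDS, 1 equiv, THF, −78 °C) with 15 gives diethyl {(2E,4E,6E,8E,10E)-11-[(2R,6S,7aR)-6-hydroxy-4,4,7a-trimethyl-2,4,5,6,7,7a-hexahydro-1-benzofuran-2-yl]-2,7-dimethyldodeca-2,4,6,8,10-pentaen-1-yl}phosphonate F8.
  - A second Horner–Wadsworth–Emmons reaction of F8 with 18 returns to the route at 23.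

**Step 3.**
- What may go wrong: 1,2-reduction of the enone may compete, or O-sulfonylation of the hindered boron-complexed enolate may be incomplete.
- Fallback: set out from 3 and hydrogenate the alkene (H2, Pd/C, EtOAc) to (4S)-2,2,6-trimethyl-4-(triethylsilyloxy)cyclohexanone F9 (C6 epimers, which converge). Deprotonation at the only α-CH (KHMDS, THF, −78 °C) and trapping with PhNTf2 returns to the route at 5.

## Further compounds

F1 | step 9 | (2E)-3-[(2S,6S,7aR)-6-(benzoyloxy)-3-iodo-4,4,7a-trimethyl-2,4,5,6,7,7a-hexahydro-1-benzofuran-2-yl]but-2-en-1-yl benzoate (same spatial arrangement as 13) | O=C(OC/C=C(\C)[C@H]1C(I)=C2C(C)(C)C[C@H](OC(=O)c3ccccc3)C[C@@]2(C)O1)c1ccccc1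
F0 | step 8 | none | none
F2 | step 12 | (E)-5-[(R)-4-(chloroacetoxy)-2,6,6-trimethylcyclohex-1-en-1-yl]-3-methylpent-2-en-4-yn-1-yl benzoate | CC1(C)C[C@H](OC(=O)CCl)CC(C)=C1C#C/C(C)=C/COC(=O)c1ccccc1
F3 | step 12 | (E)-5-[(R)-4-hydroxy-2,6,6-trimethylcyclohex-1-en-1-yl]-3-methylpent-2-en-4-yn-1-yl benzoate | CC1(C)C[C@H](O)CC(C)=C1C#C/C(C)=C/COC(=O)c1ccccc1
F4 | step 12 | (E)-5-[(1S,4S,6S)-4-hydroxy-2,2,6-trimethyl-7-oxabicyclo[4.1.0]heptan-1-yl]-3-methylpent-2-en-4-yn-1-yl benzoate | C[C@]12C[C@@H](O)CC(C)(C)[C@@]1(C#C/C(C)=C/COC(=O)c1ccccc1)O2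
F5 | step 12 | (2E)-3-methyl-5-[(1S,2R,4S)-1,2,4-trihydroxy-2,6,6-trimethylcyclohexyl]pent-2-en-4-yn-1-yl benzoate | O=C(OC/C=C(C)/C#C[C@@]1(O)C(C)(C)C[C@H](O)C[C@@]1(C)O)c1ccccc1
F6 | step 17 | (2E,4E,6E)-1,8-dibromo-2,7-dimethylocta-2,4,6-triene | BrC/C(C)=C/C=C/C=C(C)/CBr
F7 | step 17 | tetraethyl [(2E,4E,6E)-2,7-dimethylocta-2,4,6-triene-1,8-diyl]bis(phosphonate) | CCOP(=O)(OCC)C/C(C)=C/C=C/C=C(C)/CP(=O)(OCC)OCC
F8 | step 17 | diethyl {(2E,4E,6E,8E,10E)-11-[(2R,6S,7aR)-6-hydroxy-4,4,7a-trimethyl-2,4,5,6,7,7a-hexahydro-1-benzofuran-2-yl]-2,7-dimethyldodeca-2,4,6,8,10-pentaen-1-yl}phosphonate | CCOP(=O)(OCC)C/C(C)=C/C=C/C=C(C)/C=C/C=C(\C)[C@H]1C=C2C(C)(C)C[C@H](O)C[C@@]2(C)O1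
F9 | step 3 | (4S)-2,2,6-trimethyl-4-(triethylsilyloxy)cyclohexanone (both C6 epimers) | CC1(C)C[C@@H](O[Si](CC)(CC)CC)CC(C)C1=O
A1 | alternative 1 | (3S,5R,6R,3′S,5′R,6′S)-5′,6′-epoxy-5,6,5′,6′-tetrahydro-β,β-carotene-3,5,6,3′-tetrol (latoxanthin) | C[C@@]12C[C@@H](O)CC(C)(C)[C@]1(/C=C/C(C)=C/C=C/C(C)=C/C=C/C=C(C)/C=C/C=C(C)/C=C/[C@@]1(O)C(C)(C)C[C@H](O)C[C@@]1(C)O)O2
A2 | alternative 2 | (R)-4-[(1E,3E)-5-hydroxy-3-methylpenta-1,3-dien-1-yl]-3,5,5-trimethylcyclohex-3-en-1-ol | OC/C=C(C)/C=C/C1=C(C)C[C@@H](O)CC1(C)C
A3 | alternative 2 | (3S,5R,8R)-5,8-epidioxy analogue of 14 (carotenoid locants; 14 with an O–O bridge between C5 and C8) | OC/C=C(\C)[C@H]1C=C2C(C)(C)C[C@H](O)C[C@@]2(C)OO1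
A4 | alternative 3 | (2E,4S)-5-[(Z)-(2R,4S)-4-(benzoyloxy)-2-hydroxy-2,6,6-trimethylcyclohexylidene]-4-[(methoxycarbonyl)oxy]-3-methylpent-2-en-1-yl benzoate | C[C@@]1(O)C[C@@H](OC(=O)c2ccccc2)CC(C)(C)/C1=C/[C@H](OC(=O)OC)/C(C)=C/COC(=O)c1ccccc1
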